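(The earlier runs and the new flask come from a simulation with made-up constants; the scatter is artificial.)

The product comes in two hands, and the first thing I want is the ratio between them.

| setting | birch | larch | flask |
|---|---|---|---|
| left-handed substrate | 0.19 M | 0.19 M | 0.19 M |
| right-handed substrate | 0.19 M | 0.19 M | 0.19 M |
| coupling partner | 0.21 M | 0.31 M | 0.418 M |
| free catalyst | 3.8 mM | 3.8 mM | 3.8 mM |
| remark | run made earlier | run made earlier |  |
| time |  |  | 2.5 d |

- birch (time / d: left-handed product / %, right-handed product / %, left-handed substrate / %): 0.250: 6.2, 3.6, 44.4; 0.833: 9.1, 5.2, 42.0; 1.25: 11.4, 6.2, 41.8; 2.00: 11.1, 5.3, 41.8; 3.00: 9.8, 6.3, 41.5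
- larch (time / d: left-handed product / %, right-handed product / %, left-handed substrate / %): 0.250: 8.1, 3.9, 41.4; 0.417: 10.2, 5.7, 40.3; 0.833: 12.1, 7.2, 40.2; 1.67: 13.4, 7.6, 38.6; 3.00: 13.5, 6.9, 39.5

(scatter of a reading: 0.5 percentage points)

- excess of left-handed product over right-handed product in the product at 3.0 h
- excess of left-handed product over right-handed product in the product at 2.5 d
- part of the left-handed substrate and right-handed substrate charged together that has reacted at 2.5 d

- free catalyst is single-handed; left-handed substrate and right-handed substrate are mirror images of each other, charged as a racemate, each of them at the stated concentration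
- what was read earlier has a scatter of 0.5 percentage points, one standard deviation
- an excess is the difference of the two amounts in percent of their sum
- an excess is below zero if the other one leads

Does the left-handed substrate run down faster than the right-handed one? From a fixed stock, the larch run would hold 36.5% of left-handed substrate at 3.00 d. It reads 39.5%, and what is unreacted there, shared equally between the two substrates, is 39.8% each. So in larch the two substrates interconvert and stay about equal.

What does that give the product? If both hands form on the same catalyst with the same partner, I divide one rate by the other. Catalyst, partner and time drop out, and with equal substrates the product ratio holds still. Pooled over both runs, left-handed product over right-handed product reads 1.81, and I carry this pooled product ratio as a reading with its scatter. I reckon an excess of 28.9% at both asked times.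

Where does the product stop? At 3.00 d the two products together read 16.1% in birch and 20.4% in larch. Larch has 1.48 times the partner of birch but 1.27 times the product, a smaller gain. The new flask has more partner than larch, so I expect it to stop somewhat above larch.

The forecast gives 30%, 28% and 24.5%, holding that “the 1 mol% catalyst dies”.

The flask gives 29.1%, 28.3% and 25.1%.

    coupling partner + free catalyst + left-handed substrate → free catalyst + left-handed product (k = 0.0120 L² mol⁻² s⁻¹)
    coupling partner + free catalyst + right-handed substrate → free catalyst + right-handed product (k = 0.00640 L² mol⁻² s⁻¹)
    left-handed substrate ⇌ right-handed substrate (k = 1.70 × 10⁻⁵ s⁻¹)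
    free catalyst → spent catalyst A (k = 2.10 × 10⁻⁵ s⁻¹)
    coupling partner + free catalyst → spent catalyst B (k = 6.40 × 10⁻⁶ L mol⁻¹ s⁻¹)
    2 coupling partner → homo dimer (k = 4.20 × 10⁻⁵ L mol⁻¹ s⁻¹)

At 2.50 d the right-handed substrate leads by 0.0478% of what remains, and the exchange has a relaxation half-life of 0.236 d, shorter than the run. Split by 1.81, the 25.1% reacted gives 16.2% of left-handed product, and the flask holds 16.1%.

The neighbour with 1.0 M of partner reacts 37.8%. There 1.81 gives an excess of 28.9% and 24.3% of left-handed product. The computed neighbour has 26.7% and 24.0%.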